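**Plan**

- Retrosynthesis: the C4 acid comes from a fluoride-labile ester. The epoxydiol ring comes from a 2-alkyl-5-methyl-1,4-benzoquinone through a temporary cyclopentadiene ring (adduct, epoxide, hydride, cycloreversion), and the quinone from a 2,5-dimethoxyarene. C7=C8–CH3 comes from a C8 ketone via its enol triflate. After a C1=C2 double bond is written in, C3–C4 and C5–C10 are cut together (retro-[4+2]). The acyclic trienal is cut at C2–C1 (Stille), C4=C5 (metathesis), C10≡C1 (homologation, carboalumination) and C8–C9 (aldol).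
- Enabling feature: rings A and B hide a 1,7,9-decatriene. The diene is C10=C1–C2=C3, the dienophile is C4=C5 activated by the C4 carboxyl carbon (as CHO), and C6–C9 is the four-carbon tether. One intramolecular [4+2] therefore makes both rings, both quaternary carbons (C4, C10) and C5.
- Forward order: aryl side chain, syn-aldol, alkyne, iodo-diene and enal, trienal, rings A+B (step 10), C8 ketone, Δ7-CH3, quinone, norbornene-masked adduct, oxirane, diol, cycloreversion, acid.
- Stereochemistry: C8 and C9 come from the auxiliary-controlled aldol (C8–O is a temporary stereocentre that later becomes the enol triflate carbon). C4, C5 and C10 come from the cycloaddition (E-enal, endo mode, chair tether with both substituents equatorial). The four oxirane and carbinol centres come from one catalyst-controlled quinone Diels–Alder face, followed by convex-face epoxidation and hydride addition.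
- Numbering used below: decalin atoms as in drimane (ring A = C1–C5, C10; ring B = C5–C10; C11 = CH2 on C9; C12 = CH3 on C8; β = face of the C10 methyl). The six-membered oxygenated ring is C1'–C6', counted from the carbon that carries C11 toward the CH= carbon. Ar = 2,5-dimethoxy-4-methylphenyl.

Key step: step 10

Remark: in step 17 the oxazaborolidinium ion has to send cyclopentadiene to the quinone face that later carries the two hydroxyls; one calibration run settles which enantiomer is used.

**Route**

Step 1
Reactants: 1 2,5-dimethoxy-4-methylbenzaldehyde; 2 Meldrum's acid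
Product: 5 3-(2,5-dimethoxy-4-methylphenyl)propanoic acid, via arylidene Meldrum's acid 3 (not isolated), via benzyl Meldrum's acid 4 (not isolated)
Conditions: HCO2H/Et3N (5:2), 100 °C
Reagents that add atoms: none
Why: Knoevenagel condensation, conjugate reduction of the alkylidene by formate and hydrolysis–decarboxylation in the same hot medium (tandem reductive Knoevenagel) should give the saturated acid directly.

Step 2
Reactants: 5 3-(2,5-dimethoxy-4-methylphenyl)propanoic acid; 6 (S)-4-benzylthiazolidine-2-thione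
Product: 7 (S)-4-benzyl-3-[3-(2,5-dimethoxy-4-methylphenyl)propanoyl]thiazolidine-2-thione
Conditions: EDC·HCl, DMAP (cat.), CH2Cl2, 0 °C → rt
Reagents that add atoms: none
Why: Carbodiimide N-acylation attaches the auxiliary that controls the aldol face and later allows direct reduction to the aldehyde.

Step 3
Reactants: 7 N-acyl thiazolidinethione; 8 pent-4-enal
Product: 10 (S)-4-benzyl-3-[(2S,3R)-2-(ArCH2)-3-hydroxyhept-6-enoyl]thiazolidine-2-thione, via titanium enolate 9 (not isolated)
Conditions: TiCl4 (1.05 equiv), i-Pr2NEt (1.1 equiv), N-methylpyrrolidinone (1 equiv), CH2Cl2, 0 °C; then 8, −78 → 0 °C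
Reagents that add atoms: none
Why: Soft enolisation gives the (Z)-enolate 9, which should add through a closed chair transition state on the face away from the auxiliary benzyl group (Evans-syn titanium aldol of an N-acyl thiazolidinethione), setting C9 (S) and C8 (R) together.

Step 4
Reactants: 10 syn-aldol adduct
Product: 11 (S)-4-benzyl-3-[(2S,3R)-2-(ArCH2)-3-(triethylsilyloxy)hept-6-enoyl]thiazolidine-2-thione
Conditions: Et3SiOTf, 2,6-lutidine, CH2Cl2, −78 °C
Reagents that add atoms: triethylsilyl trifluoromethanesulfonate, CC[Si](CC)(CC)OS(=O)(=O)C(F)(F)F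
Why: Silylation blocks retro-aldol cleavage and supplies the C8 substituent that has to sit equatorial in step 10.

Step 5
Reactants: 11 silylated aldol adduct
Product: 12 (2S,3R)-2-(ArCH2)-3-(triethylsilyloxy)hept-6-enal
Conditions: i-Bu2AlH, CH2Cl2, −78 °C
Reagents that add atoms: none
Why: N-Acyl thiazolidinethiones are reduced at low temperature only to the aldehyde stage through a stable aluminium hemiaminal, so C9 should not epimerise and 6 is recovered.

Step 6
Reactants: 12 aldehyde
Product: 13 (3R,4R)-3-(ArCH2)-4-(triethylsilyloxy)oct-7-en-1-yne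
Conditions: dimethyl (1-diazo-2-oxopropyl)phosphonate, K2CO3, MeOH, 0 °C → rt
Reagents that add atoms: dimethyl (1-diazo-2-oxopropyl)phosphonate, COP(=O)(OC)C(=[N+]=[N-])C(C)=O
Why: Ohira–Bestmann (Seyferth–Gilbert) homologation turns CHO into the terminal alkyne C10≡C1 under weakly basic conditions that α-branched β-silyloxy aldehydes tolerate.

Step 7
Reactants: 13 alkyne
Product: 15 (1E,3R,4R)-3-(ArCH2)-1-iodo-2-methyl-4-(triethylsilyloxy)octa-1,7-diene, via alkenylalane 14 (not isolated)
Conditions: AlMe3, Cp2ZrCl2 (cat.), H2O (1 equiv), CH2Cl2, −20 °C; then I2, THF, −30 → 0 °C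
Reagents that add atoms: trimethylaluminium, C[Al](C)C; iodine, II
Why: Zirconium-catalysed syn-carboalumination (Negishi) puts CH3 on C10 and aluminium on C1 of the alkyne only, and iodinolysis with retention should give the (E)-iodide with C9 trans to iodine.

Step 8
Reactants: 15 alkenyl iodide; 16 methacrolein (excess)
Product: 17 (2E,6R,7R,8E)-7-(ArCH2)-9-iodo-2,8-dimethyl-6-(triethylsilyloxy)nona-2,8-dienal
Conditions: second-generation Hoveyda–Grubbs catalyst RuCl2(H2IMes)(=CH-C6H4-2-O-i-Pr) (5 mol%), CH2Cl2, 40 °C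
Reagents that add atoms: none
Why: Cross metathesis of the only monosubstituted alkene with methacrolein should give the (E)-2-methyl enal, the trisubstituted alkenyl iodide being inert to the ruthenium carbene.

Step 9
Reactants: 17 iodo enal
Product: 18 (2E,6R,7R,8E)-7-(ArCH2)-2,8-dimethyl-6-(triethylsilyloxy)undeca-2,8,10-trienal
Conditions: tributyl(vinyl)stannane, Pd2(dba)3, AsPh3, CuI, N-methylpyrrolidinone, rt
Reagents that add atoms: tributyl(vinyl)stannane, C=C[Sn](CCCC)(CCCC)CCCC
Why: Stille coupling with retention of alkene geometry completes the (E)-diene under neutral conditions that spare the enal and the silyl ether.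

Step 10
Reactants: 18 trienal
Product: 19 9β-(ArCH2)-4β,10β-dimethyl-8α-(triethylsilyloxy)-trans-octal-1-ene-4α-carbaldehyde (5α-H)
Conditions: Me2AlCl (1.5 equiv), CH2Cl2, −78 → −20 °C
Reagents that add atoms: none
Why: Coordination of Me2AlCl to the aldehyde lowers the dienophile LUMO, and C4=C5 should add suprafacially across C3 and C10 of the s-cis diene in a concerted, asynchronous [4π+2π] process; the closest known reaction type is the Lewis-acid-promoted intramolecular Diels–Alder reaction of (E)-2-methyl-2,8,10-trienals to trans-fused octalins with a quaternary formyl carbon. Ring A is the new cyclohexene itself (bonds C3–C4 and C5–C10), and ring B closes through the same C5–C10 bond as the fused ring of a 1,7,9-decatriene (type 1 mode, tether C6–C9 in a chair). At C4 the (E)-enal geometry is transferred stereospecifically (CHO cis to H-5, CH3 β); at C5 and C10 the endo-aldehyde, tether-exo transition state gives the trans ring fusion with the inside methyl of the (E)-C10=C1 bond axial. The π-face is fixed by C8 and C9, because only one chair has both the silyloxy and the ArCH2 group equatorial and avoids a syn-diaxial C8–O/C10–CH3 contact, which makes the C10 methyl β. The step therefore needs endo over exo selectivity (secured by the Lewis acid and the E-dienophile) and diastereofacial selectivity (secured by the two matched tether substituents), at a temperature low enough that 1,5-hydrogen shift of the Z-methyl diene does not compete.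

Step 11
Reactants: 19 octalin aldehyde
Product: 20 9β-(ArCH2)-4β,10β-dimethyl-8α-(triethylsilyloxy)-trans-decalin-4α-carbaldehyde
Conditions: H2 (1 atm), Pd/C, EtOAc, rt
Reagents that add atoms: none
Why: Heterogeneous hydrogenation saturates the only C=C (C1=C2), while the neopentyl aldehyde and the silyl ether should survive in a non-protic solvent.

Step 12
Reactants: 20 decalin aldehyde
Product: 22 9β-(ArCH2)-4β,10β-dimethyl-8-oxo-trans-decalin-4α-carboxylic acid, via hydroxy aldehyde 21 (not isolated)
Conditions: CrO3, H2SO4, H2O, acetone, 0 °C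
Reagents that add atoms: water, O
Why: Aqueous chromic acid (Jones oxidation, hexavalent chromium) cleaves the triethylsilyl ether, oxidises the C8 alcohol to the ketone and the aldehyde hydrate to the acid in one operation, and C9 keeps its equatorial, thermodynamically preferred configuration.

Step 13
Reactants: 22 keto acid
Product: 23 2-(trimethylsilyl)ethyl 9β-(ArCH2)-4β,10β-dimethyl-8-oxo-trans-decalin-4α-carboxylate
Conditions: Me3SiCH2CH2OH, PPh3, DIAD, THF, 0 °C → rt
Reagents that add atoms: 2-(trimethylsilyl)ethanol, C[Si](C)(C)CCO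
Why: In the Mitsunobu esterification the carboxylate attacks the activated primary alcohol, so the quaternary C4 does not slow it, and the ester can later be removed by fluoride.

Step 14
Reactants: 23 keto ester
Product: 25 C7=C8 enol triflate of 23, via potassium enolate 24 (not isolated)
Conditions: KN(SiMe3)2, THF, −78 °C; then PhNTf2, −78 → 0 °C
Reagents that add atoms: N-phenylbis(trifluoromethanesulfonimide), O=S(=O)(N(c1ccccc1)S(=O)(=O)C(F)(F)F)C(F)(F)F
Why: Kinetic deprotonation should occur at the C7 methylene and not at the hindered tertiary C9–H, and O-triflation of 24 fixes the double bond at C7=C8.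

Step 15
Reactants: 25 enol triflate
Product: 26 2-(trimethylsilyl)ethyl 9β-(ArCH2)-4β,8,10β-trimethyl-trans-octal-7-ene-4α-carboxylate
Conditions: MeZnCl, Pd(PPh3)4 (5 mol%), THF, 50 °C
Reagents that add atoms: methylzinc chloride, C[Zn]Cl
Why: Negishi coupling of the alkenyl triflate replaces OTf by CH3 with the double bond position retained, giving the drim-7-ene unit and C9 in its final configuration.

Step 16
Reactants: 26 dimethoxyarene
Product: 27 2-methyl-5-(decalinylmethyl)-1,4-benzoquinone (decalinyl = the C9 substituent of 26)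
Conditions: (NH4)2Ce(NO3)6, MeCN/H2O, 0 °C
Reagents that add atoms: water, O
Why: Oxidative demethylation of the 1,4-dimethoxyarene by tetravalent cerium gives the p-quinone within minutes, faster than any reaction at the trisubstituted alkene.

Step 17
Reactants: 27 quinone; 28 cyclopenta-1,3-diene
Product: 29 endo cyclopentadiene adduct across C3'=C4' (ring-fusion CH3 and H on the convex face)
Conditions: B-(o-tolyl)oxazaborolidine of α,α-diphenylprolinol·HNTf2 (20 mol%, the enantiomer that furnishes 29), CH2Cl2, −78 °C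
Reagents that add atoms: none
Why: In this Lewis-acid-catalysed endo Diels–Alder reaction of a quinone the bulky chiral oxazaborolidinium ion should bind the carbonyl lone pair on the side of the methyl-bearing alkene, away from the decalinylmethyl group, so the diene adds to the C(CH3)=CH bond from one face, masking it and creating the convex/concave bias used in steps 18 and 19.

Step 18
Reactants: 29 adduct
Product: 30 1',6'-epoxide of 29 (oxirane on the convex face)
Conditions: 30% H2O2, Na2CO3, acetone/H2O, 0 °C
Reagents that add atoms: hydrogen peroxide, OO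
Why: Weitz–Scheffer epoxidation of the remaining enedione double bond should occur from the convex face of the cis-fused adduct, and the ring-fusion methyl prevents enolisation to a hydroquinone.

Step 19
Reactants: 30 epoxy diketone
Product: 31 2',5'-diol of 30 (both OH on the concave face, anti to the oxirane)
Conditions: NaBH4, MeOH/CH2Cl2, −20 °C
Reagents that add atoms: none
Why: Borohydride should attack both ketones from the same convex face, placing both hydroxyls anti to the oxirane and cis to each other, while the hindered ester is untouched.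

Step 20
Reactants: 31 tricyclic epoxy diol
Product: 32 2-(trimethylsilyl)ethyl ester of the target
Conditions: Ph2O (degassed), 230 °C, sealed tube
Reagents that add atoms: none
Why: Thermal retro-Diels–Alder reaction expels cyclopentadiene and restores the C3'=C4'(CH3) double bond without touching the four ring stereocentres.

Step 21
Reactants: 32 silylethyl ester
Product: 33 target acid CNP0358222.2
Conditions: Bu4NF, THF, 0 °C → rt; then AcOH
Reagents that add atoms: none
Why: Fluoride attacks silicon of the 2-(trimethylsilyl)ethyl ester, which fragments to ethylene and the carboxylate, a cleavage remote from the hindered C4 and mild enough for the epoxy diol.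

**Compound list**

1 | 2,5-dimethoxy-4-methylbenzaldehyde | COc1cc(C=O)c(OC)cc1C | starting material
2 | Meldrum's acid (2,2-dimethyl-1,3-dioxane-4,6-dione) | CC1(C)OC(=O)CC(=O)O1 | starting material
3 | 5-(2,5-dimethoxy-4-methylbenzylidene) Meldrum's acid | COc1cc(C=C2C(=O)OC(C)(C)OC2=O)c(OC)cc1C | intermediate
4 | 5-(2,5-dimethoxy-4-methylbenzyl) Meldrum's acid | COc1cc(CC2C(=O)OC(C)(C)OC2=O)c(OC)cc1C | intermediate
5 | 3-(2,5-dimethoxy-4-methylphenyl)propanoic acid | COc1cc(CCC(=O)O)c(OC)cc1C | intermediate
6 | (S)-4-benzylthiazolidine-2-thione | S=C1N[C@@H](Cc2ccccc2)CS1 | starting material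
7 | (S)-4-benzyl-3-[3-(2,5-dimethoxy-4-methylphenyl)propanoyl]thiazolidine-2-thione | COc1cc(CCC(=O)N2[C@@H](Cc3ccccc3)CSC2=S)c(OC)cc1C | intermediate
8 | pent-4-enal | C=CCCC=O | starting material
9 | trichlorotitanium (Z)-enolate of 7 | COc1cc(C/C=C(\O[Ti](Cl)(Cl)Cl)N2[C@@H](Cc3ccccc3)CSC2=S)c(OC)cc1C | intermediate
10 | (S)-4-benzyl-3-[(2S,3R)-2-(ArCH2)-3-hydroxyhept-6-enoyl]thiazolidine-2-thione | C=CCC[C@@H](O)[C@H](Cc1cc(OC)c(C)cc1OC)C(=O)N1[C@@H](Cc2ccccc2)CSC1=S | intermediate
11 | triethylsilyl ether of 10 | C=CCC[C@@H](O[Si](CC)(CC)CC)[C@H](Cc1cc(OC)c(C)cc1OC)C(=O)N1[C@@H](Cc2ccccc2)CSC1=S | intermediate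
12 | (2S,3R)-2-(ArCH2)-3-(triethylsilyloxy)hept-6-enal | C=CCC[C@@H](O[Si](CC)(CC)CC)[C@H](Cc1cc(OC)c(C)cc1OC)C=O | intermediate
13 | (3R,4R)-3-(ArCH2)-4-(triethylsilyloxy)oct-7-en-1-yne | C=CCC[C@@H](O[Si](CC)(CC)CC)[C@H](Cc1cc(OC)c(C)cc1OC)C#C | intermediate
14 | (E)-alkenyl(dimethyl)alane from 13 | C=CCC[C@@H](O[Si](CC)(CC)CC)[C@H](Cc1cc(OC)c(C)cc1OC)/C(C)=C/[Al](C)C | intermediate
15 | (1E,3R,4R)-3-(ArCH2)-1-iodo-2-methyl-4-(triethylsilyloxy)octa-1,7-diene | C=CCC[C@@H](O[Si](CC)(CC)CC)[C@H](Cc1cc(OC)c(C)cc1OC)/C(C)=C/I | intermediate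
16 | methacrolein | CC(=C)C=O | starting material
17 | (2E,6R,7R,8E)-7-(ArCH2)-9-iodo-2,8-dimethyl-6-(triethylsilyloxy)nona-2,8-dienal | O=C/C(C)=C/CC[C@@H](O[Si](CC)(CC)CC)[C@H](Cc1cc(OC)c(C)cc1OC)/C(C)=C/I | intermediate
18 | (2E,6R,7R,8E)-7-(ArCH2)-2,8-dimethyl-6-(triethylsilyloxy)undeca-2,8,10-trienal | O=C/C(C)=C/CC[C@@H](O[Si](CC)(CC)CC)[C@H](Cc1cc(OC)c(C)cc1OC)/C(C)=C/C=C | intermediate
19 | 9β-(ArCH2)-4β,10β-dimethyl-8α-(triethylsilyloxy)-trans-octal-1-ene-4α-carbaldehyde | COc1cc(C[C@H]2[C@H](O[Si](CC)(CC)CC)CC[C@@H]3[C@]2(C)C=CC[C@@]3(C)C=O)c(OC)cc1C | intermediate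
20 | 9β-(ArCH2)-4β,10β-dimethyl-8α-(triethylsilyloxy)-trans-decalin-4α-carbaldehyde | COc1cc(C[C@H]2[C@H](O[Si](CC)(CC)CC)CC[C@@H]3[C@]2(C)CCC[C@@]3(C)C=O)c(OC)cc1C | intermediate
21 | 8α-hydroxy aldehyde (desilylated 20) | COc1cc(C[C@H]2[C@H](O)CC[C@@H]3[C@]2(C)CCC[C@@]3(C)C=O)c(OC)cc1C | intermediate
22 | 9β-(ArCH2)-4β,10β-dimethyl-8-oxo-trans-decalin-4α-carboxylic acid | COc1cc(C[C@H]2C(=O)CC[C@@H]3[C@]2(C)CCC[C@@]3(C)C(=O)O)c(OC)cc1C | intermediate
23 | 2-(trimethylsilyl)ethyl ester of 22 | COc1cc(C[C@H]2C(=O)CC[C@@H]3[C@]2(C)CCC[C@@]3(C)C(=O)OCC[Si](C)(C)C)c(OC)cc1C | intermediate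
24 | potassium C7=C8 enolate of 23 | COc1cc(C[C@H]2C([O-])=CC[C@@H]3[C@]2(C)CCC[C@@]3(C)C(=O)OCC[Si](C)(C)C)c(OC)cc1C.[K+] | intermediate
25 | C7=C8 enol triflate of 23 | COc1cc(C[C@H]2C(OS(=O)(=O)C(F)(F)F)=CC[C@@H]3[C@]2(C)CCC[C@@]3(C)C(=O)OCC[Si](C)(C)C)c(OC)cc1C | intermediate
26 | 2-(trimethylsilyl)ethyl 9β-(ArCH2)-4β,8,10β-trimethyl-trans-octal-7-ene-4α-carboxylate | COc1cc(C[C@H]2C(C)=CC[C@@H]3[C@]2(C)CCC[C@@]3(C)C(=O)OCC[Si](C)(C)C)c(OC)cc1C | intermediate
27 | 2-methyl-5-(decalinylmethyl)-1,4-benzoquinone | CC1=CC(=O)C(C[C@H]2C(C)=CC[C@@H]3[C@]2(C)CCC[C@@]3(C)C(=O)OCC[Si](C)(C)C)=CC1=O | intermediate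
28 | cyclopenta-1,3-diene | C1=CCC=C1 | starting material
29 | endo cyclopentadiene adduct of 27 across C3'=C4' | C[C@]12[C@H]3C=C[C@H](C3)[C@H]1C(=O)C(C[C@H]4C(C)=CC[C@@H]5[C@]4(C)CCC[C@@]5(C)C(=O)OCC[Si](C)(C)C)=CC2=O | intermediate
30 | convex-face 1',6'-epoxide of 29 | C[C@]12[C@H]3C=C[C@H](C3)[C@H]1C(=O)[C@]4(C[C@H]5C(C)=CC[C@@H]6[C@]5(C)CCC[C@@]6(C)C(=O)OCC[Si](C)(C)C)O[C@@H]4C2=O | intermediate
31 | 2',5'-diol of 30 (both OH concave, anti to the oxirane) | C[C@]12[C@H]3C=C[C@H](C3)[C@H]1[C@@H](O)[C@]4(C[C@H]5C(C)=CC[C@@H]6[C@]5(C)CCC[C@@]6(C)C(=O)OCC[Si](C)(C)C)O[C@@H]4[C@H]2O | intermediate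
32 | 2-(trimethylsilyl)ethyl ester of the target | CC1=C[C@@H](O)[C@]2(C[C@H]3C(C)=CC[C@@H]4[C@]3(C)CCC[C@@]4(C)C(=O)OCC[Si](C)(C)C)O[C@@H]2[C@H]1O | intermediate
33 | CNP0358222.2 | CC1=C[C@@H](O)[C@]2(C[C@H]3C(C)=CC[C@@H]4[C@]3(C)CCC[C@@]4(C)C(=O)O)O[C@@H]2[C@H]1O | target

**Count and risks**

Total steps: 21. Longest linear sequence: 21 steps (1 → 33); 2, 6, 8, 16 and 28 enter directly.

Steps most likely to fail:

1. Step 10. Both new bonds end at a carbon that becomes quaternary and the diene must reach an s-cis form with an inside methyl, so the cycloaddition may be slow; the exo (cis-fused) mode or acid-induced isomerisation of the diene could then take over. The fallback sets out from 18 and comes back at 19. Trienal 18 is treated with 1,2-bis(trimethylsilyloxy)ethane and Me3SiOTf (cat.) in CH2Cl2 at −78 °C to give the 1,3-dioxolane of trienal 18 F1. More Me3SiOTf at −78 → −40 °C opens the dioxolane to an oxygen-stabilised allyl cation, a much stronger dienophile, which should add stepwise to the diene (cationic Diels–Alder reaction of an α,β-unsaturated acetal) through the same chair tether to give the 1,3-dioxolane of aldehyde 19 F2. Mild hydrolysis (PPTS, acetone/H2O) returns 19.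

2. Step 17. The chiral acid may not fully control which ring double bond and which quinone face the diene attacks. The fallback sets out from 27 and comes back at 29. Cyclopentadiene is added without catalyst (CH2Cl2, 0 → 25 °C); 29 is separated by chromatography from the facial diastereomer of adduct 29 F3 (a diastereomer, because the decalin is a single enantiomer). F3 is returned to 27 by cycloreversion (o-dichlorobenzene, 200 °C) and recycled, so stereocontrol rests on separation and recycling instead of catalysis.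

3. Step 20. At 230 °C dehydration or oxirane opening by the free neighbouring hydroxyls may compete with the cycloreversion. The fallback sets out from 31 and comes back at 33. Diol 31 is silylated (Et3SiOTf, 2,6-lutidine, CH2Cl2, −40 °C) to the bis(triethylsilyl) ether of 31 F4. Thermolysis of this hydroxyl-free compound (Ph2O, 230 °C, or flash vacuum pyrolysis) should give the bis(triethylsilyl) ether of 32 F5. Excess Bu4NF in THF then removes both silyl ethers and the silylethyl ester together to give 33.

**Further compounds**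

F1 | step 10 | 1,3-dioxolane of trienal 18 | O1CCOC1/C(C)=C/CC[C@@H](O[Si](CC)(CC)CC)[C@H](Cc1cc(OC)c(C)cc1OC)/C(C)=C/C=C
F2 | step 10 | 1,3-dioxolane of aldehyde 19 | COc1cc(C[C@H]2[C@H](O[Si](CC)(CC)CC)CC[C@@H]3[C@]2(C)C=CC[C@@]3(C)C4OCCO4)c(OC)cc1C
F3 | step 17 | facial diastereomer of adduct 29 | C[C@@]12[C@@H]3C=C[C@@H](C3)[C@@H]1C(=O)C(C[C@H]4C(C)=CC[C@@H]5[C@]4(C)CCC[C@@]5(C)C(=O)OCC[Si](C)(C)C)=CC2=O
F4 | step 20 | bis(triethylsilyl) ether of 31 | C[C@]12[C@H]3C=C[C@H](C3)[C@H]1[C@@H](O[Si](CC)(CC)CC)[C@]4(C[C@H]5C(C)=CC[C@@H]6[C@]5(C)CCC[C@@]6(C)C(=O)OCC[Si](C)(C)C)O[C@@H]4[C@H]2O[Si](CC)(CC)CC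
F5 | step 20 | bis(triethylsilyl) ether of 32 | CC1=C[C@@H](O[Si](CC)(CC)CC)[C@]2(C[C@H]3C(C)=CC[C@@H]4[C@]3(C)CCC[C@@]4(C)C(=O)OCC[Si](C)(C)C)O[C@@H]2[C@H]1O[Si](CC)(CC)CC
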